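**Retrosynthetic overview**

- The target is the 5,10-cis-fused labdane (13S)-8α-hydroxy-10-epi-labdan-15-yl acetate. The C8 alcohol is installed last by Markovnikov hydration of C7=C8, after hydrogenation of a ring A alkene.
- Feature: in ring B (C5–C10) the unit C5–C4(CH3)2 lies beside the quaternary C10. With one extra bond from C4 to C7 this is a pinane (cyclobutane C4–C5–C6–C7), so ring A (C1–C5, C10) is cut at C3–C4 and C4 is tied back to C7.
- Key disconnection: an acid-triggered cascade on a tetrasubstituted pinene. Protonation at C9, cleavage of C7–C4 and capture of the C4 cation by the allyl group on C10 set C9 and close ring A. Ring B comes from the chiral pool; ring A forms second.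
- The pinene is built on (+)-nopinone: C10 by two conjugate additions (allyl, then methyl anti to the bridge), the C9 chain by aldol condensation and conjugate reduction, the C8 methyl by enol triflate coupling.
- The C11–C15 chain with C13 comes from (R)-methyl hydrogen 3-methylglutarate.

Key step: step 11

Remark: positions are given in labdane numbering. The C11–C15 unit is an end-differentiated 3-methylpentane-1,5-diol (five chain carbons), so a glutarate half-ester is the matching chiral building block.

**Route**

Step 1
Reactants: 1 (1R,5S)-(+)-nopinone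
Product: 2 (1R,5R)-apoverbenone (6,6-dimethylbicyclo[3.1.1]hept-3-en-2-one)
Conditions: IBX, DMSO–PhF, 70 °C
Reagents that add atoms: none
Why: Nicolaou IBX dehydrogenation of a ketone to its enone; only C3–C4 of the pinane can be desaturated because the other α-carbon is a bridgehead, and no stereocentre is touched.

Step 2
Reactants: 2 (1R,5R)-apoverbenone
Product: 3 [(4-allyl-6,6-dimethylbicyclo[3.1.1]hept-2-en-2-yl)oxy]trimethylsilane, allyl anti to the gem-dimethyl bridge
Conditions: allylMgBr, CuBr·SMe2, Me3SiCl, THF, −78 °C; Et3N, cold aq. NaHCO3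
Reagents that add atoms: allylmagnesium bromide C=CC[Mg]Br; chlorotrimethylsilane C[Si](C)(C)Cl
Why: Conjugate addition of allylcopper with Me3SiCl trapping (Lipshutz conditions) gives the 1,4-adduct as its silyl enol ether; the reagent enters anti to the gem-dimethyl bridge, although this centre is erased in step 3.

Step 3
Reactants: 3 silyl enol ether
Product: 4 (1R,5S)-4-allyl-6,6-dimethylbicyclo[3.1.1]hept-3-en-2-one
Conditions: IBX, 4-methoxypyridine N-oxide (MPO), DMSO, 25 °C
Reagents that add atoms: none
Why: Nicolaou dehydrogenation of a silyl enol ether with IBX·MPO at room temperature restores the enone under neutral conditions, so the allyl alkene is not drawn into conjugation.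

Step 4
Reactants: 5 (R)-methyl hydrogen 3-methylglutarate
Product: 7 methyl (3R)-5-(tert-butyldimethylsilyloxy)-3-methylpentanoate, via hydroxy ester 6 (not isolated)
Conditions: BH3·SMe2, THF, 0 °C to rt; MeOH, concentrate; then t-BuMe2SiCl, imidazole, DMF, rt
Reagents that add atoms: tert-butyldimethylsilyl chloride CC(C)(C)[Si](C)(C)Cl
Why: Borane reduces the free carboxylic acid chemoselectively beside the methyl ester, and the crude hydroxy ester is silylated at once (silyl ether protection) before it can lactonise; the stereocentre is not involved.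

Step 5
Reactants: 7 silyloxy ester
Product: 8 (3R)-5-(tert-butyldimethylsilyloxy)-3-methylpentanal
Conditions: i-Bu2AlH, CH2Cl2, −78 °C; aq. potassium sodium tartrate
Reagents that add atoms: none
Why: Partial reduction of a methyl ester by i-Bu2AlH at −78 °C stops at the aluminium hemiacetal, which gives the aldehyde on work-up without touching the β-stereocentre.

Step 6
Reactants: 4 allyl enone; 8 aldehyde
Product: 10 4-allyl-3-[(3R)-5-(tert-butyldimethylsilyloxy)-1-hydroxy-3-methylpentyl]-4,6,6-trimethylbicyclo[3.1.1]heptan-2-one (epimers at ring C3 and the carbinol carbon), via lithium enolate 9 (not isolated)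
Conditions: Me2CuLi, Et2O, −30 to 0 °C; then 8, THF, −78 °C; aq. NH4Cl
Reagents that add atoms: lithium dimethylcuprate [Li+].C[Cu-]C
Why: Tandem cuprate conjugate addition–aldol reaction: methyl is delivered anti to the gem-dimethyl bridge, which fixes the quaternary centre (labdane C10) with allyl syn to the bridge, and the only possible enolate (the other α-carbon is a bridgehead) adds to 8; the new C3 and carbinol centres are removed in steps 7 and 8.

Step 7
Reactants: 10 aldol adduct
Product: 12 4-allyl-3-[(3S)-5-(tert-butyldimethylsilyloxy)-3-methylpentylidene]-4,6,6-trimethylbicyclo[3.1.1]heptan-2-one (alkene geometry not defined), via mesylate 11 (not isolated)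
Conditions: MsCl, Et3N, CH2Cl2, 0 °C; then DBU, rt
Reagents that add atoms: none
Why: Mesylation and DBU-induced E1cB elimination of the β-hydroxy ketone give the conjugated alkylidene ketone, whose alkene geometry is without consequence.

Step 8
Reactants: 12 alkylidene ketone
Product: 14 4-allyl-3-[(3S)-5-(tert-butyldimethylsilyloxy)-3-methylpentyl]-4,6,6-trimethylbicyclo[3.1.1]hept-2-en-2-yl trifluoromethanesulfonate, via lithium enolate 13 (not isolated)
Conditions: LiBH(s-Bu)3, THF, −78 °C; then PhNTf2, −78 °C to rt
Reagents that add atoms: N-phenylbis(trifluoromethanesulfonimide) O=S(=O)(N(c1ccccc1)S(=O)(=O)C(F)(F)F)C(F)(F)F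
Why: Conjugate reduction of the s-cis alkylidene ketone, whose carbonyl is screened by the bridgehead and the quaternary carbon, gives the tetrasubstituted enolate regiospecifically, and PhNTf2 traps it on oxygen (Selectride reduction–enolate triflation).

Step 9
Reactants: 14 enol triflate
Product: 15 tert-butyl{[(3S)-5-(4-allyl-2,4,6,6-tetramethylbicyclo[3.1.1]hept-2-en-3-yl)-3-methylpentyl]oxy}dimethylsilane
Conditions: MeMgBr, Fe(acac)3 (10 mol %), THF–NMP, −20 to 0 °C
Reagents that add atoms: methylmagnesium bromide C[Mg]Br
Why: Iron-catalysed Kumada-type cross-coupling of an alkenyl triflate with MeMgBr (Fürstner conditions) installs the C8 methyl without moving the alkene; the silyl ether and terminal alkene are inert.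

Step 10
Reactants: 15 silyl ether
Product: 17 (3S)-5-(4-allyl-2,4,6,6-tetramethylbicyclo[3.1.1]hept-2-en-3-yl)-3-methylpentyl acetate (allyl syn to the gem-dimethyl bridge), via primary alcohol 16 (not isolated)
Conditions: Bu4NF, THF, rt; then Ac2O, Et3N, DMAP (cat.), rt
Reagents that add atoms: acetic anhydride CC(=O)OC(C)=O
Why: Fluoride desilylation and in situ DMAP-catalysed acetylation exchange the silyl ether for the acetate, which unlike a silyl ether or free alcohol withstands the acid of step 11.

Step 11
Reactants: 17 tetrasubstituted pinene acetate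
Product: 18 (13S)-10-epi-labda-2,7-dien-15-yl acetate (5α-H, 9α-H, 10α-CH3)
Conditions: TfOH (20 mol %), CH2Cl2–(CF3)2CHOH (4:1), −40 °C; Et3N
Reagents that add atoms: none
Why: Proposed new method: the acid protonates the C8=C9 alkene at C9 to give a tertiary cyclobutylcarbinyl cation at C8, the strained C7–C4 bond cleaves to leave C7=C8 and a tertiary C4 cation, and the terminal carbon C3 of the allyl group on C10 bonds to C4 before the C2 cation loses a proton; the closest known reactions are the acid-induced opening of the pinene cyclobutane to the p-menthenyl cation and Brønsted-acid cation–olefin cyclization onto a monosubstituted alkene. Ring A closes by 6-endo attack of C2=C3 on C4 (bond C3–C4), since the 5-exo mode would need a primary cation. The one new stereocentre, C9, is set by the face of protonation: the gem-dimethyl bridge covers one face, and the C7–C4 bond that breaks feeds the C8 p-lobe on that same side, so the proton should enter from the open face in an anti sense, syn to the C10 methyl, leaving C11 cis to C1. C5 and C10 are carried over unchanged, and because the allyl group sits on the same side of ring B as the bond from C5 to C4, only the cis-fused decalin can form. The step needs protonation of the tetrasubstituted alkene rather than the allyl alkene (tertiary cation plus strain release against a secondary cation), ring closure rather than proton loss from the C4 cation (that loss is reversible under acid, the cyclization is not) and no acid migration of C7=C8 into the tetrasubstituted position, which low temperature and a catalytic acid in a cation-stabilising medium are chosen to limit; any ring A alkene regioisomer converges in step 12.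

Step 12
Reactants: 18 diene acetate
Product: 19 (13S)-10-epi-labd-7-en-15-yl acetate
Conditions: H2 (3 atm), RhCl(PPh3)3 (10 mol %), benzene–EtOH, rt
Reagents that add atoms: none
Why: Homogeneous hydrogenation with Wilkinson's catalyst reduces the cis-disubstituted ring A alkene far faster than the hindered trisubstituted C7=C8 alkene, and no stereocentre is formed.

Step 13
Reactants: 19 monoene acetate
Product: 20 (5S,8R,9R,10R,13S)-8-hydroxylabdan-15-yl acetate, the target
Conditions: Co(acac)2 (20 mol %), PhSiH3, O2 (1 atm), i-PrOH, rt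
Reagents that add atoms: dioxygen O=O
Why: Mukaiyama hydration (cobalt-mediated hydrogen atom transfer, then O2 capture) is Markovnikov and gives the tertiary C8 alcohol; in the cis-decalin the axial C1 methylene of ring A and the C9 chain screen one face of the C8 radical, so oxygen should enter on the face of H9 and the C10 methyl.

**Compound list**

1 | (1R,5S)-(+)-nopinone, 6,6-dimethylbicyclo[3.1.1]heptan-2-one | O=C1CC[C@H]2C[C@@H]1C2(C)C | starting material
2 | (1R,5R)-apoverbenone, 6,6-dimethylbicyclo[3.1.1]hept-3-en-2-one | O=C1C=C[C@H]2C[C@@H]1C2(C)C | intermediate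
3 | [(4-allyl-6,6-dimethylbicyclo[3.1.1]hept-2-en-2-yl)oxy]trimethylsilane, bridgeheads as in 1, allyl anti to the gem-dimethyl bridge | C[Si](C)(C)OC1=C[C@@H](CC=C)[C@H]2C[C@@H]1C2(C)C | intermediate
4 | (1R,5S)-4-allyl-6,6-dimethylbicyclo[3.1.1]hept-3-en-2-one | O=C1C=C(CC=C)[C@H]2C[C@@H]1C2(C)C | intermediate
5 | (R)-methyl hydrogen 3-methylglutarate, (3R)-5-methoxy-3-methyl-5-oxopentanoic acid | C[C@@H](CC(=O)OC)CC(=O)O | starting material
6 | methyl (3R)-5-hydroxy-3-methylpentanoate | C[C@@H](CC(=O)OC)CCO | intermediate
7 | methyl (3R)-5-(tert-butyldimethylsilyloxy)-3-methylpentanoate | C[C@@H](CC(=O)OC)CCO[Si](C)(C)C(C)(C)C | intermediate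
8 | (3R)-5-(tert-butyldimethylsilyloxy)-3-methylpentanal | C[C@@H](CC=O)CCO[Si](C)(C)C(C)(C)C | intermediate
9 | lithium 4-allyl-4,6,6-trimethylbicyclo[3.1.1]hept-2-en-2-olate (4-methyl anti, 4-allyl syn to the gem-dimethyl bridge) | [Li+].[O-]C1=C[C@](C)(CC=C)[C@H]2C[C@@H]1C2(C)C | intermediate
10 | 4-allyl-3-[(3R)-5-(tert-butyldimethylsilyloxy)-1-hydroxy-3-methylpentyl]-4,6,6-trimethylbicyclo[3.1.1]heptan-2-one (epimers at ring C3 and the carbinol carbon) | O=C1C(C(O)C[C@H](C)CCO[Si](C)(C)C(C)(C)C)[C@](C)(CC=C)[C@H]2C[C@@H]1C2(C)C | intermediate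
11 | methanesulfonate of 10 | O=C1C(C(OS(C)(=O)=O)C[C@H](C)CCO[Si](C)(C)C(C)(C)C)[C@](C)(CC=C)[C@H]2C[C@@H]1C2(C)C | intermediate
12 | 4-allyl-3-[(3S)-5-(tert-butyldimethylsilyloxy)-3-methylpentylidene]-4,6,6-trimethylbicyclo[3.1.1]heptan-2-one (alkene geometry not defined) | O=C1C(=CC[C@H](C)CCO[Si](C)(C)C(C)(C)C)[C@](C)(CC=C)[C@H]2C[C@@H]1C2(C)C | intermediate
13 | lithium 4-allyl-3-[(3S)-5-(tert-butyldimethylsilyloxy)-3-methylpentyl]-4,6,6-trimethylbicyclo[3.1.1]hept-2-en-2-olate | [Li+].[O-]C1=C(CC[C@H](C)CCO[Si](C)(C)C(C)(C)C)[C@](C)(CC=C)[C@H]2C[C@@H]1C2(C)C | intermediate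
14 | 4-allyl-3-[(3S)-5-(tert-butyldimethylsilyloxy)-3-methylpentyl]-4,6,6-trimethylbicyclo[3.1.1]hept-2-en-2-yl trifluoromethanesulfonate | FC(F)(F)S(=O)(=O)OC1=C(CC[C@H](C)CCO[Si](C)(C)C(C)(C)C)[C@](C)(CC=C)[C@H]2C[C@@H]1C2(C)C | intermediate
15 | tert-butyl{[(3S)-5-(4-allyl-2,4,6,6-tetramethylbicyclo[3.1.1]hept-2-en-3-yl)-3-methylpentyl]oxy}dimethylsilane (allyl syn to the gem-dimethyl bridge) | CC1=C(CC[C@H](C)CCO[Si](C)(C)C(C)(C)C)[C@](C)(CC=C)[C@H]2C[C@@H]1C2(C)C | intermediate
16 | (3S)-5-(4-allyl-2,4,6,6-tetramethylbicyclo[3.1.1]hept-2-en-3-yl)-3-methylpentan-1-ol | OCC[C@@H](C)CCC1=C(C)[C@@H]2C[C@@H](C2(C)C)[C@@]1(C)CC=C | intermediate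
17 | (3S)-5-(4-allyl-2,4,6,6-tetramethylbicyclo[3.1.1]hept-2-en-3-yl)-3-methylpentyl acetate (allyl syn to the gem-dimethyl bridge) | CC(=O)OCC[C@@H](C)CCC1=C(C)[C@@H]2C[C@@H](C2(C)C)[C@@]1(C)CC=C | intermediate
18 | (13S)-10-epi-labda-2,7-dien-15-yl acetate | CC(=O)OCC[C@@H](C)CC[C@@H]1[C@]2(C)CC=CC(C)(C)[C@@H]2CC=C1C | intermediate
19 | (13S)-10-epi-labd-7-en-15-yl acetate | CC(=O)OCC[C@@H](C)CC[C@@H]1[C@]2(C)CCCC(C)(C)[C@@H]2CC=C1C | intermediate
20 | (5S,8R,9R,10R,13S)-8-hydroxylabdan-15-yl acetate, (13S)-8α-hydroxy-10-epi-labdan-15-yl acetate | CC(=O)OCC[C@@H](C)CC[C@@H]1[C@]2(C)CCCC(C)(C)[C@@H]2CC[C@@]1(C)O | target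

**Step count**

Total: 13 steps. Longest linear sequence: 11 steps (1, 2, 3, 6, 7, 8, 9, 10, 11, 12, 13 from (+)-nopinone); steps 4 and 5 make the side-chain aldehyde.

**Steps most likely to fail**

Step 11. The C8 cation may undergo a Wagner–Meerwein shift instead of fragmenting. The C4 cation may lose a proton faster than the weakly nucleophilic vinyl group adds. Prolonged acid may also move C7=C8 into the tetrasubstituted position and so erase C9. The fallback interrupts the cascade and uses two reaction types with direct precedent. Setting out from 17, dilute aqueous acid (0.1 M H2SO4, acetone–H2O, rt), the conditions that hydrate α-pinene to α-terpineol, should protonate C9 from the same open face, open the cyclobutane and let water trap the C4 cation, giving the monocyclic C4 tertiary alcohol F1. F1 is then ionised with SnCl4 in CH2Cl2 at −78 °C in a Johnson-type cation–olefin cyclization from a tertiary carbinol with a vinyl terminator, which comes back to the route at 18.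

Step 13. Capture of the planar C8 radical by O2 may discriminate poorly between the two faces and give the C8 epimer. The fallback sets out from 19: mCPBA (NaHCO3, CH2Cl2, 0 °C), a bulkier oxidant that adds in a concerted way and should keep to the open face, gives the 7,8-epoxide F2. LiAlH4 (THF, 0 °C to reflux) delivers hydride to the less substituted C7, leaves the oxygen on C8 and also cleaves the acetate, giving the 8,15-diol F3. Ac2O/pyridine at 0 °C acetylates only the primary hydroxyl and comes back to the route at 20.

Step 6. Conjugate addition to the β,β-disubstituted enone may be slow and compete with deprotonation of its doubly allylic CH2, and the aldol equilibrium may lie on the side of the hindered enolate. The fallback sets out from 4: Me2CuLi with Me3SiCl (faster addition, enolate trapped on oxygen) gives the trimethylsilyl enol ether F4. A Mukaiyama aldol addition of F4 to 8 (BF3·OEt2, CH2Cl2, −78 °C), which does not revert under the conditions, comes back to the route at 10.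

Further compounds
F1 | step 11 | (3S)-5-[6-allyl-5-(2-hydroxypropan-2-yl)-2,6-dimethylcyclohex-2-en-1-yl]-3-methylpentyl acetate, side chain, allyl and hydroxypropyl groups mutually cis on the ring | CC(=O)OCC[C@@H](C)CC[C@@H]1[C@](C)(CC=C)[C@H](C(C)(C)O)CC=C1C
F2 | step 13 | (13S)-7,8-epoxy-10-epi-labdan-15-yl acetate, epoxide oxygen on the face of H9 and the C10 methyl | CC(=O)OCC[C@@H](C)CC[C@@H]1[C@]2(C)CCCC(C)(C)[C@@H]2C[C@H]3O[C@@]13C
F3 | step 13 | (13S)-10-epi-labdane-8α,15-diol | OCC[C@@H](C)CC[C@@H]1[C@]2(C)CCCC(C)(C)[C@@H]2CC[C@@]1(C)O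
F4 | step 6 | [(4-allyl-4,6,6-trimethylbicyclo[3.1.1]hept-2-en-2-yl)oxy]trimethylsilane, 4-methyl anti and 4-allyl syn to the gem-dimethyl bridge | C[Si](C)(C)OC1=C[C@](C)(CC=C)[C@H]2C[C@@H]1C2(C)C
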